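You take over these flasks, and the question is how many links each holds when you come back.

| flask | first end groups | second end groups | temperature | remark | time |
|---|---|---|---|---|---|
| ochre | 0.10 M | 0.070 M | 80 °C | run made earlier |  |
| blue | 0.10 M | 0.052 M | 80 °C | run made earlier |  |
| cedar | 0.40 M | 0.105 M | 40 °C |  | 2.5 h |
| larch | 0.10 M | 0.105 M | 40 °C |  | 2.5 h |
| maple | 0.025 M | 0.105 M | 80 °C |  | 2.5 h |
| ash | 0.025 M | 0.105 M | 40 °C |  | 2.5 h |
| elm | 0.10 M | 0.105 M | 80 °C |  | 2.5 h |
| alder | 0.40 M | 0.105 M | 80 °C |  | 2.5 h |

1. ranking by amount of links, in percent of the first end groups charged, from high to low, at 2.5 h (cedar / larch / maple / ash / elm / alder)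
2. the amount of links, in percent of the first end groups charged of the flask you put first, at 2.5 h
3. the amount of links, in percent of the first end groups charged of the flask you put last, at 2.5 h

The earlier runs:

| run | time / min | links / % | first end groups / % |
|---|---|---|---|
| ochre | 8.00 | 17.6 | 82.3 |
| ochre | 15.0 | 28.3 | 71.8 |
| ochre | 25.0 | 36.8 | 61.6 |
| ochre | 30.0 | 39.9 | 57.9 |
| blue | 8.00 | 13.7 | 86.8 |
| blue | 15.0 | 21.3 | 79.1 |
| blue | 25.0 | 29.1 | 70.6 |
| blue | 30.0 | 30.9 | 66.9 |

(each reading ± 0.3 percentage points)

Each first end group that reacts takes one second end group. From the last ochre reading, rate = k·c_first·c_second gives k = 0.415 L mol⁻¹ min⁻¹, and blue gives 0.424 L mol⁻¹ min⁻¹.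

Maple is at 80 °C with second end groups in excess, but the excess is too small to call the decay pseudo-first-order: with its first end groups used up, maple's second end groups would stand at 76.2% of their charge. Maple's starting time is 23.0 min, one over k times the charged concentration of the more plentiful end group: call this the fill time. Your 2.5 h is 6.53 fill times, and the second-order solution for unequal charges, which counts that fall, leaves by my reckoning 0.525% of maple's first end groups.

But watch the leak, the charge standing neither as links nor as first end groups. In ochre it grew from 0.1 percentage points to 2.2 points. Kept at that pace, it puts maple near 89.0%, my own figure.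

So don't let maple run on: after 4 fill times, the same reckoning leaves 3.66% of its first end groups to make links. The runs don't show what temperature does, so I give no figure for the cooler flasks.

The forecast says maple > elm > ash > larch > cedar > alder, with 97.5% on top and 10% at the bottom: “The mechanism is a guess, but it matters when excess A persists for hours.” I share its order, but my maple stands lower.

The flasks give maple > elm > ash > larch > cedar > alder, with 79.9% in maple and 11.4% in alder.

    links + by-product → side product (k = 0.0890 M⁻¹ min⁻¹, Ea = 62.0 kJ mol⁻¹)
    first end groups + second end groups → links + by-product (k = 0.410 M⁻¹ min⁻¹, Ea = 70.0 kJ mol⁻¹)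
    (constants at 80 °C)

In maple, first end groups stand at 0.557%, and links fell from 85.6% at 1.25 h to 79.9% at 2.50 h, with side product at 19.5%. The neighbour is alder charged with 0.42 M of second end groups, 1.05 equiv. Its fill time is 5.74 min, so 26.1 of them pass. Reckoned for unequal charges as in maple, that leaves 1.89% of first end groups, and the flask holds 1.93%. Side product there stands at 78.6% and links at 19.4%.

The earlier runs and the new flask were computed from invented constants, and the scatter is random.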